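The data were computed with made-up constants; scatter was added.

A one-step world turns each Q lost into one X, and before charging anything new we can hold that picture against the elm run.

all flasks: Q 0.20 M

| charge | D | remark | time |
|---|---|---|---|
| elm | 0.33 M | run made earlier |  |
| Monday's | 0.220 M |  | 1.0 h |
| Saturday's | 0.220 M |  | 1.3 h |

elm run (percent of the Q charged)

| time / min | X / % | Q / % |
|---|---|---|
| 0.833 | 7 | 92 |
| 2.50 | 10 | 81 |
| 4.00 | 16 | 74 |
| 6.00 | 20 | 69 |
| 10.0 | 28 | 58 |
| 12.0 | 30 | 52 |

(each reading ± 2 percentage points)

- which of the two there is more of at the end, Monday's (L / X)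
- which of the two there is more of at the end, Saturday's (L / X)
- final X, as a percentage of the Q charged, in Monday's
- final X, as a percentage of the Q charged, in Saturday's

- a reading or a percentage of X counts all its forms, free or not

The decision is how long to leave the flask at the lower charge of D, 0.220 M: is Saturday's 1.3 h worth waiting for over Monday's 1.0 h? At the last elm reading, 12.0 min, X stands at 30 % while 48.0 % of the Q has gone, so the one-step picture fails, and the ratio of the two is 0.625. This ratio, X found per Q lost (the selectivity), we call the X share; it is read from two readings, each with a scatter of 2 percentage points. We take the rest of the Q lost to be L, and the X share is more than 0.5, so we expect more X than L in both flasks.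

For the Q lost we keep the one-step reckoning, with one D taken per Q. The elm fall to 52 % gives a rate constant, and one over that constant times the new D charge is a time of 22.9 min. With it we reckon 25.2 % of the Q left in Monday's and 20.0 % in Saturday's. The X share then gives 46.7 % and 50.0 % of X, so the extra 18.0 min buys 3.3 points.

The forecast, which reads “parallel routes to X and L”, puts X ahead in both flasks, with 46 % for Monday's and 49 % for Saturday's, slightly lower than our figures.

Monday's ends at 48.9 % of X against 16.5 % of L, and Saturday's at 52.7 % against 17.0 %.

    Q + D → X (k = 0.139 M⁻¹ min⁻¹)
    Q + 2 D → L (k = 0.357 M⁻² min⁻¹)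
    D + X → J (k = 0.00291 M⁻¹ min⁻¹)
    Z ⇌ X, rate k4*(cs4 - [X]) while solid is left; crystals form when [X] > cs4 (solubility = 0.0760 M, k = 4.53 min⁻¹)

The wait bought 3.8 points of X. Monday's still held 34 % of its Q at 1.00 h, more than the 25.2 % we reckoned. Its X share comes to 0.741, against the 0.625 read in the elm run at 0.33 M of D and 12.0 min. Saturday's, with 30 % of its Q left at 1.30 h, has an X share of 0.753.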